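(The earlier runs and the new flask were computed with made-up constants; noise was put on by code.)

What I wanted to know was how much of the substrate in the flask had reacted by 1.0 h, and what, if anything, had stopped it.

the same everywhere: initiator 25 µM

| flask | substrate | partner | remark | time |
|---|---|---|---|---|
| Monday's | 0.50 mM | 0.90 mM | run made earlier |  |
| Thursday's | 2 mM | 0.90 mM | run made earlier |  |
| flask | 1.0 mM | 0.900 mM |  | 1.0 h |

| run | time / min | substrate / % | target / % |
|---|---|---|---|
| Monday's | 3.00 | 37.8 | 17.0 |
| Monday's | 10.0 | 35.3 | 1.2 |
| Monday's | 15.0 | 32.7 | 1.3 |
| Monday's | 25.0 | 31.5 | 0.3 |
| Monday's | 40.0 | 31.9 | 1.6 |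
| Thursday's | 8.00 | 72.5 | 1.2 |
| Thursday's | 15.0 | 70.0 | 0 |
| Thursday's | 20.0 | 72.2 | 0 |
| Thursday's | 30.0 | 72.1 | 0 |
| Thursday's | 40.0 | 73.0 | 0 |

(each reading ± 1 percentage point)

- at 1.0 h, what has stopped the reaction, if anything has (the partner has run out first / it is still moving / forward and back rates have come level / all of the substrate has reacted)
- how much of the substrate has reacted by 1.0 h

- in percentages every species weighs as the substrate in it: one ended chains B counts as two
- what was read earlier has a scatter of 1 percentage point, one standard deviation
- steps under discussion: initiator -> 2 initiating radical; substrate + initiating radical -> capped initiator + first chain carrier; partner + first chain carrier -> target + second chain carrier; substrate + second chain carrier -> by-product + first chain carrier; first chain carrier -> ended carrier; 2 second chain carrier -> ended chains A; 2 first chain carrier -> ended chains B; target -> over-reaction product; partner -> decomposed reagent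
- the reaction counts as stopped when no species that holds the substrate changes by six tenths of a point or more over the second half of the time

I took the settings in turn. By hand, a longer time helps while the substrate still moves, but Monday's substrate went from 31.5% at 25.0 min to 31.9% at 40.0 min, inside the scatter, so I expected nothing from more time. Partner and initiator stood equal in both runs, so the readings were silent on them, although I expected more of either to carry the chain further. More substrate should raise the amount used, and it did: the flat readings gave 0.342 mM used on Monday and 0.549 mM on Thursday. Both are less than the partner charged, so if the partner was the limiting reagent, some of it had left by another path.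

This flask's [substrate] lies midway between those runs on a logarithmic scale. Averaging them gave my partner ratio, the substrate used, by whatever step, per partner charged, 49.5%, and so a conversion of 44.5%.

The forecast said: the partner has run out first, on the ground that “partner is lost by its own decomposition”, and it gave 47% reacted, above my figure.

The flask gave: the partner has run out first, with 46.5% reacted, 0% of the partner left at 1.00 h, and a partner ratio of 51.7% against my 49.5%.

    initiator → 2 initiating radical (k = 0.00220 s⁻¹)
    substrate + initiating radical → capped initiator + first chain carrier (k = 1.60 × 10⁷ M⁻¹ s⁻¹)
    partner + first chain carrier → target + second chain carrier (k = 1.90 × 10⁶ M⁻¹ s⁻¹)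
    substrate + second chain carrier → by-product + first chain carrier (k = 1.80 × 10⁶ M⁻¹ s⁻¹)
    first chain carrier → ended carrier (k = 2.00 s⁻¹)
    2 second chain carrier → ended chains A (k = 6.30 × 10⁸ M⁻¹ s⁻¹)
    2 first chain carrier → ended chains B (k = 4.10 × 10⁶ M⁻¹ s⁻¹)
    target → over-reaction product (k = 0.00760 s⁻¹)
    partner → decomposed reagent (k = 0.0340 s⁻¹)

In this flask the partner's half-life by decomposition alone, 0.340 min, was shorter than the substrate's half-life by its step with the second chain carrier, 0.80 min at 0.00283 h, and 0.482 mM of decomposed reagent stood beside 0.415 mM of by-product. The neighbouring flask with 0.10 mM of initiator held 0.329 mM of decomposed reagent beside 0.562 mM of by-product, and its partner ratio was 84.7%.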